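**Numbering.** Drimane numbering is used for each half: ring A = C1–C5 and C10; ring B = C5–C10; C11 on C9; C12 (methyl) on C8; C13 and C14 on C4; C15 (methyl) on C10. Primed numbers denote the second half. Compound numbers 1–17 are those of the steps and the compound list.

## Analysis of the target

Compound 17 is a C30H50 hydrocarbon built from two identical drim-8-ene units. In each unit a cyclohexane ring A is trans-fused to a cyclohexene ring B that holds a tetrasubstituted C8=C9 double bond, and C9 and C9′ are tied together by the C11–C11′ ethano bridge. There are four stereocentres, C5, C10, C5′ and C10′, all S. Within each half H-5 and the C15 methyl are trans across the ring fusion, and both halves have the same handedness, so the molecule is C2-symmetric and not meso. The only functional groups are the two tetrasubstituted olefins, which can migrate under acid (to C7=C8 or to the exocyclic C8=C12 position) and are open to allylic autoxidation. Every heteroatom used during the synthesis therefore has to be removed again. The difficulty lies in the congested contiguous array C4 (gem-dimethyl)–C5–C10 (quaternary)–C9 (fully substituted sp2), in placing the olefin at C8=C9 without isomers, and in controlling absolute configuration in two halves that must match. The strategy rests on ring A: C5 and C10 are vicinal, and their exocyclic branches (C6 on C5, C9 on C10) are trans. This is the pattern left by conjugate addition at C5 and enolate trapping at C10 of 2,4,4-trimethylcyclohex-2-en-1-one (6), whose carbonyl carbon is C1. The bridge C9–C11–C11′–C9′, oxygenated at both ends in such a product, is succinaldehyde (5).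

## Retrosynthetic reasoning

**17 ⇒ 16.** Both C8=C9 double bonds are cut, which opens rings B and B′ and gives tetraene 16, with a C9 methylene and a C8 isopropenyl group in each half. These are the only functional groups of 17, so a disconnection here leaves no trace to erase. In the forward direction a double six-membered ring-closing metathesis has to form two tetrasubstituted olefins. It fixes the olefin position by construction and needs no acid. Closing ring B last also means that only ring A has to carry stereochemical information.

**16 ⇒ 15 ⇒ 14 ⇒ 13.** The C9 methylene carbons are traced back to the C9 ketones of diketone 15, these to the carbinols of diol 14, and the carbinols to the silyl ethers of 13. This brings C9 to the carbinol oxidation level, where the C9–C10 bond is an aldol bond. Forward, this requires desilylation, oxidation and methylenation of a ketone flanked by the quaternary C10.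

**13 ⇒ 12 ⇒ 11 ⇒ 10.** An oxygen is put back on C1: thiocarbonyl ester 12, alcohol 11, ketone 10. The C1 carbonyl is absent from 17, but it is what makes C10 an enolate carbon and C5 a conjugate acceptor position. Forward, the ketone is reduced and the alcohol removed by radical deoxygenation. The C9 oxygen must be told apart from the C1 oxygen throughout, hence the silyl ethers.

**10 ⇒ 9.** Removal of the silyl groups gives bis-aldol 9, a twofold β-hydroxy ketone. The protection is needed only so that the C1 ketone can be deleted without touching C9.

**9 ⇒ 6 (twice) + 3 + 5.** This is the central disconnection. The aldol bonds C9–C10 and C9′–C10′ and the conjugate-addition bonds C5–C6 and C5′–C6′ are cut. These four bonds flank all four stereocentres. Cutting them returns ring A intact as the purchasable enone 6, which already carries the gem-dimethyl group and the C15 methyl. The C6–C7–C8(C12) unit comes from the dialkylzinc 3, and the bridge is dialdehyde 5. No other set of cuts gives three such simple partners, and the twofold symmetry lets one operation serve both halves. The forward reaction has to select the enone face at C5 with a chiral copper catalyst, bring the aldehyde to C10 on the face opposite the new C5 side chain, and consume both aldehyde groups of 5.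

**3 ⇒ 1 and 5 ⇒ 4.** Dialkylzinc 3 goes back through Grignard reagent 2 to two molecules of bromide 1, and dialdehyde 5 to the cyclic bis-acetal 4. Both are short, standard preparations, so the risk of the route stays in the key step.

## Alternatives that were turned down

**Alternative 1:** double Birch reductive methylation.
- Disconnection: the C10–C15 bonds of both halves, with each ring B traced back to a benzene ring. The whole C9–C11–C11′–C9′ core then comes from the bibenzyl bis-benzamide A2.
- Forward key step: dissolving-metal reduction of both arene rings of A2 to amide enolates and their C-methylation, directed by the prolinol-ether amide auxiliaries, to give the bis(cyclohexadiene carboxamide) A1.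
- For: auxiliary-controlled formation of quaternary C10 is a dependable reaction class. The C8=C9 olefins fall out of the reduction regiochemistry, and the bridge is present from the start.
- Against: A1 contains ring B only and two of the four stereocentres. The amide carbon must become C1; C2–C4 with the gem-dimethyl group must be added; ring A must be closed onto C5; the C5 oxygen must be removed; H-5 must be set trans to C15; and the auxiliaries must be cleaved at neopentyl positions. All of this is done twice, while an acid-sensitive skipped diene and enol ether are carried along.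
- Comparison: it is stronger in the reliability of the stereodefining event and needs no late metathesis. The chosen strategy instead delivers the complete carbon set of ring A and both stereocentres of each half in one operation, with no annulation to follow.

**Alternative 2:** double Stille coupling on a two-carbon linchpin.
- Disconnection: C9–C11 and C9′–C11′ as sp2–sp2 bonds. The bridge becomes the distannane A5 and each half the bicyclic enol triflate A4.
- Forward key step: two molecules of A4 couple with A5 under a zerovalent palladium catalyst with chloride and copper additives to give triene A3. Saturation of C11=C11′ then finishes the synthesis.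
- For: high convergence. Both stereocentres of each half are already in A4, whose parent ketone can come from the chiral pool, so absolute configuration is secure. The endgame after the key step is a single step, against eight here.
- Against: A4 is a tetrasubstituted enol triflate with the quaternary C10 next to the reacting carbon. Transmetalation and reductive elimination at such a centre are slow and must succeed twice on one linchpin. The central olefin of the conjugated triene A3 must then be reduced without 1,4- or 1,6-addition, which would move the flanking olefins out of C8=C9. The ketone behind A4 is not purchasable and costs several steps, and tin is used stoichiometrically.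
- Comparison: it is stronger in convergence, endgame length and certainty of configuration. The chosen strategy offers purchasable achiral building blocks, a bridge that is saturated from the outset, and an olefin position fixed by ring closure instead of by a selective reduction.

**Alternative 3:** two-directional epoxy-polyene tetracyclisation.
- Disconnection: C4–C5 and C9–C10 in both halves, which opens all four rings and leads to the acyclic bis-epoxide bis-allylsilane A7.
- Forward key step: a Lewis acid opens both epoxides at C4. Each end folds chair–chair, the C5=C10 olefin attacks C4, the allylsilane attacks C10 through C9, and loss of silicon leaves an exocyclic C8 methylene. The product is the tetracyclic diol A6.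
- For: it has the greatest bond-forming power of all options, closing four rings with the C5/C10 relationship set by olefin geometry and chair folding and absolute configuration set by the epoxides. The chosen key step closes no ring.
- Against: A6 overshoots this target. Two C3 hydroxyls must be removed. The exocyclic olefins must be isomerised to C8=C9, which erases the C9 centres the cascade set and, under acid, gives mixtures with the C7=C8 isomers independently in two rings. A7 itself needs a long linear assembly (two enantioselective epoxidations, geometrically defined trisubstituted olefins and allylsilanes, a bridge-forming coupling), and two cascades in one molecule multiply the partial-cyclisation channels.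
- Comparison: it is stronger in complexity gained per step and in precedent for the oxygenated relatives. The chosen strategy sets only the stereocentres that survive in 17, starts from a purchasable ring A, and defines the olefin position by construction.

Key step: step 3

**Assumptions.**
- Enone 6 is taken as purchasable.
- The (S,R,R)-phosphoramidite is taken to show the sense of induction known for unsubstituted cyclohex-2-enone, which corresponds to the S centre needed at C5. If the hindered enone responds with the opposite sense, the (R,S,S)-ligand is used and nothing else changes.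

## Route

Step 1
Reactants: 1 4-bromo-2-methylbut-1-ene (2.0 equiv)
Product: 3 bis(3-methylbut-3-en-1-yl)zinc, via Grignard reagent 2 (not isolated)
Conditions: Mg (2.4 equiv), I2 (cat.), Et2O, reflux; ZnCl2 (1.0 equiv), Et2O, 0 °C → rt; 1,4-dioxane, filtration under Ar; distillation in vacuo
Reagents that add atoms: zinc dichloride, Cl[Zn]Cl
Why: Magnesium insertion into two equivalents of the primary homoallylic bromide followed by transmetalation of the two equivalents of Grignard reagent 2 with one equivalent of ZnCl2 is the standard route to dialkylzincs; the homoallyl/cyclopropylcarbinyl interconversion of the Grignard reagent is degenerate for this skeleton, and precipitation of the magnesium halides with dioxane followed by distillation should give the salt-free reagent that the copper catalysis needs.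

Step 2
Reactants: 4 2,5-dimethoxytetrahydrofuran (cis/trans mixture)
Product: 5 succinaldehyde (butanedial)
Conditions: H2O, 90 °C; MeOH/H2O distilled off; CH2Cl2 extraction; short-path distillation; used at once
Reagents that add atoms: water, O
Why: Acetal hydrolysis in hot water releases the dialdehyde, removal of methanol drives the equilibrium, and distillation gives the monomer, which is used immediately because it oligomerises on standing.

Step 3
Reactants: 6 2,4,4-trimethylcyclohex-2-en-1-one (2.4 equiv); 3 bis(3-methylbut-3-en-1-yl)zinc (2.9 equiv); 5 succinaldehyde (1.0 equiv)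
Product: 9 (2S,2′S,3S,3′S)-2,2′-(1,4-dihydroxybutane-1,4-diyl)bis[2,4,4-trimethyl-3-(3-methylbut-3-en-1-yl)cyclohexan-1-one] (bis-aldol; C9/C9′ carbinol epimers), via alkylzinc enolate 7 (not isolated), via mono-aldol zinc alkoxide 8 (not isolated)
Conditions: Cu(OTf)2 (2.5 mol %), (S,R,R)-L (5 mol %; L = O,O′-[(S)-1,1′-binaphthyl-2,2′-diyl] N,N-bis[(R)-1-phenylethyl]phosphoramidite), toluene, −30 °C, 6 then 3; then 5 in toluene, −30 → −10 °C; aq NH4Cl
Reagents that add atoms: none
Why: The dialkylzinc reduces Cu(OTf)2 to a monovalent copper–phosphoramidite complex, which takes a 3-methylbut-3-enyl group from zinc, binds the zinc-activated enone 6 as a π-complex and passes the alkyl group to C5 by way of a trivalent copper intermediate and reductive elimination, forming C5–C6 and leaving the alkylzinc enolate 7. Enolate 7 then adds through C10 to one aldehyde group of 5 in a closed, zinc-bridged (Zimmerman–Traxler-type) transition state to give 8, and a second molecule of 7 adds to the remaining aldehyde to give 9, so that C9–C10 and C9′–C10′ are formed. The closest known reaction type is the copper–phosphoramidite-catalysed asymmetric conjugate addition of dialkylzincs to cyclohex-2-enones with in situ aldol trapping of the zinc enolate; the α-methyl, γ,γ-dimethyl enone and the twofold trapping by a dialdehyde are extensions of it. No ring is closed in this step. C5 and C5′ are set by the ligand, which selects the enone face (S at C5). C10 and C10′ are set by the substrate: A(1,2) strain with the C10 methyl holds the new C5 side chain pseudoaxial in the half-chair enolate, and the aldehyde bonds to C10 by axial approach on the opposite face, so the C9 branch ends trans to the C6 branch; the C9 carbinol centres are not controlled and need not be. The step needs the aldol addition to outrun alkyl transfer from zinc to the aldehyde and proton transfer from the enolisable dialdehyde, which the low basicity of the zinc enolate and the inertness of residual alkylzinc groups at −30 °C should secure, and it needs both aldehyde groups to react, which the excess of 7 secures. Because two homochiral halves are joined, most of the minor enantiomer of 7 should end in a heterochiral diastereomer that can be removed later (at 15), so the C2-symmetric series should be enantiomerically purer than 7 itself.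

Step 4
Reactants: 9 bis-aldol
Product: 10 (2S,2′S,3S,3′S)-2,2′-[1,4-bis(tert-butyldimethylsilyloxy)butane-1,4-diyl]bis[2,4,4-trimethyl-3-(3-methylbut-3-en-1-yl)cyclohexan-1-one] (C9/C9′ epimers)
Conditions: TBSOTf (3 equiv), 2,6-lutidine (5 equiv), CH2Cl2, −78 → 0 °C
Reagents that add atoms: tert-butyldimethylsilyl trifluoromethanesulfonate, CC(C)(C)[Si](C)(C)OS(=O)(=O)C(F)(F)F
Why: Silylation with the silyl triflate and a hindered pyridine base is the method of choice for neopentyl secondary carbinols; the conditions are too weakly basic for retro-aldol cleavage and leave the isopropenyl groups untouched.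

Step 5
Reactants: 10 bis-silyl ether diketone
Product: 11 bis-silyl ether diol: both C1 ketones of 10 reduced to secondary alcohols, C5 and C10 unchanged (C1 and C9 epimer mixture)
Conditions: LiAlH4, Et2O, 0 °C; aq NaOH work-up
Reagents that add atoms: none
Why: Hydride reduction of a ketone; the small aluminate reaches the carbonyl next to the quaternary C10, the silyl ethers and olefins are inert, and the new C1 centres are formed as mixtures, which does not matter because C1 becomes a methylene in step 7.

Step 6
Reactants: 11 bis-silyl ether diol
Product: 12 bis[O-(1H-imidazol-1-ylcarbothioyl)] derivative of 11 (thiocarbonyl ester at each C1 oxygen)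
Conditions: 1,1′-thiocarbonyldiimidazole (4 equiv), DMAP, toluene, 100 °C
Reagents that add atoms: 1,1′-thiocarbonyldiimidazole, S=C(n1ccnc1)n1ccnc1
Why: Thioacylation of the alcohol with nucleophilic catalysis by DMAP; no alkoxide is generated, which should prevent 1,3 oxygen-to-oxygen silyl migration between the C9 and C1 oxygens that a xanthate formation with a metal hydride base would invite.

Step 7
Reactants: 12 bis(thiocarbonyl ester)
Product: 13 1,4-bis(tert-butyldimethylsilyloxy)-1,4-bis[(1S,2S)-1,3,3-trimethyl-2-(3-methylbut-3-en-1-yl)cyclohexyl]butane (C9/C9′ epimers)
Conditions: Bu3SnH (6 equiv, ≥0.5 M), AIBN (cat.), toluene, 100 °C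
Reagents that add atoms: none
Why: Barton–McCombie deoxygenation: the stannyl radical adds to sulfur, β-scission gives the secondary C1 radical, and hydrogen transfer from the stannane gives the methylene; the high stannane concentration is chosen so that this transfer outpaces cyclisation of the C1 radical onto the isopropenyl group and 1,5-hydrogen shift from the allylic C7.

Step 8
Reactants: 13 bis-silyl ether
Product: 14 1,4-bis[(1S,2S)-1,3,3-trimethyl-2-(3-methylbut-3-en-1-yl)cyclohexyl]butane-1,4-diol (C9/C9′ epimers)
Conditions: Bu4NF, THF, 60 °C
Reagents that add atoms: none
Why: Fluoride-induced desilylation; fluoride attacks silicon and not the hindered carbon, so warming should suffice for these neopentyl silyl ethers, and nothing else in the hydrocarbon framework reacts.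

Step 9
Reactants: 14 diol
Product: 15 1,4-bis[(1S,2S)-1,3,3-trimethyl-2-(3-methylbut-3-en-1-yl)cyclohexyl]butane-1,4-dione
Conditions: Dess–Martin periodinane (3 equiv), CH2Cl2, rt
Reagents that add atoms: none
Why: Dess–Martin oxidation of the secondary alcohols under near-neutral conditions; all carbinol epimers converge on one C2-symmetric diketone, which is the point at which the heterochiral diastereomer from the minor enantiomer is removed by chromatography or crystallisation.

Step 10
Reactants: 15 diketone
Product: 16 2,5-bis[(1S,2S)-1,3,3-trimethyl-2-(3-methylbut-3-en-1-yl)cyclohexyl]hexa-1,5-diene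
Conditions: Cp2Ti(μ-Cl)(μ-CH2)AlMe2 (3 equiv), pyridine (cat.), THF/toluene, −40 °C → rt
Reagents that add atoms: Cp2Ti(μ-Cl)(μ-CH2)AlMe2, C[Al-]1(C)C[Ti](C2C=CC=C2)(C2C=CC=C2)[Cl+]1
Why: Tebbe methylenation through the titanium methylidene and an oxatitanacyclobutane; the reagent is small and non-basic, so it suits enolisable ketones flanked by a quaternary carbon, and its reversible cycloaddition to the isopropenyl groups is degenerate.

Step 11
Reactants: 16 tetraene
Product: 17 1,2-bis[(4aS,8aS)-2,5,5,8a-tetramethyl-3,4,4a,5,6,7,8,8a-octahydronaphthalen-1-yl]ethane (target)
Conditions: second-generation Hoveyda–Grubbs catalyst, (H2IMes)Cl2Ru=CH(C6H4-2-OiPr) (2 × 10 mol %), toluene (5 mM), 100 °C, Ar sparge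
Reagents that add atoms: none
Why: Double ring-closing metathesis: in each half the C9 methylene and the C8 isopropenyl group close ring B as a six-membered ring with a tetrasubstituted C8=C9 bond, driven by loss of ethene; the competing closures would give a four- or a nine-membered ring and are disfavoured, no stereocentre is touched, and the olefin position is fixed by the bond that is formed.

## Compound list

1 | 4-bromo-2-methylbut-1-ene | C=C(C)CCBr | starting material
2 | (3-methylbut-3-en-1-yl)magnesium bromide | C=C(C)CC[Mg]Br | intermediate
3 | bis(3-methylbut-3-en-1-yl)zinc | C=C(C)CC[Zn]CCC(C)=C | intermediate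
4 | 2,5-dimethoxytetrahydrofuran (cis/trans mixture) | COC1CCC(OC)O1 | starting material
5 | succinaldehyde (butanedial) | O=CCCC=O | intermediate
6 | 2,4,4-trimethylcyclohex-2-en-1-one | CC1=CC(C)(C)CCC1=O | starting material
7 | (3-methylbut-3-en-1-yl)zinc (3S)-2,4,4-trimethyl-3-(3-methylbut-3-en-1-yl)cyclohex-1-en-1-olate | C=C(C)CC[C@@H]1C(C)=C(O[Zn]CCC(C)=C)CCC1(C)C | intermediate
8 | (3-methylbut-3-en-1-yl)zinc alkoxide of 4-hydroxy-4-[(1S,2S)-1,3,3-trimethyl-2-(3-methylbut-3-en-1-yl)-6-oxocyclohexyl]butanal (carbinol epimers) | O=CCCC(O[Zn]CCC(C)=C)[C@@]1(C)C(=O)CCC(C)(C)[C@@H]1CCC(C)=C | intermediate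
9 | (2S,2′S,3S,3′S)-2,2′-(1,4-dihydroxybutane-1,4-diyl)bis[2,4,4-trimethyl-3-(3-methylbut-3-en-1-yl)cyclohexan-1-one] (carbinol epimers) | OC(CCC(O)[C@@]1(C)C(=O)CCC(C)(C)[C@@H]1CCC(C)=C)[C@@]1(C)C(=O)CCC(C)(C)[C@@H]1CCC(C)=C | intermediate
10 | (2S,2′S,3S,3′S)-2,2′-[1,4-bis(tert-butyldimethylsilyloxy)butane-1,4-diyl]bis[2,4,4-trimethyl-3-(3-methylbut-3-en-1-yl)cyclohexan-1-one] (C9 epimers) | CC(C)(C)[Si](C)(C)OC(CCC(O[Si](C)(C)C(C)(C)C)[C@@]1(C)C(=O)CCC(C)(C)[C@@H]1CCC(C)=C)[C@@]1(C)C(=O)CCC(C)(C)[C@@H]1CCC(C)=C | intermediate
11 | bis-silyl ether diol: the two C1 ketones of 10 reduced to secondary alcohols, ring centres C5 and C10 as in 10 (C1 and C9 epimers) | CC(C)(C)[Si](C)(C)OC(CCC(O[Si](C)(C)C(C)(C)C)[C@@]1(C)C(O)CCC(C)(C)[C@@H]1CCC(C)=C)[C@@]1(C)C(O)CCC(C)(C)[C@@H]1CCC(C)=C | intermediate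
12 | bis[O-(1H-imidazol-1-ylcarbothioyl)] derivative of 11 at the C1 oxygens (C1 and C9 epimers) | CC(C)(C)[Si](C)(C)OC(CCC(O[Si](C)(C)C(C)(C)C)[C@@]1(C)C(OC(=S)n2ccnc2)CCC(C)(C)[C@@H]1CCC(C)=C)[C@@]1(C)C(OC(=S)n2ccnc2)CCC(C)(C)[C@@H]1CCC(C)=C | intermediate
13 | 1,4-bis(tert-butyldimethylsilyloxy)-1,4-bis[(1S,2S)-1,3,3-trimethyl-2-(3-methylbut-3-en-1-yl)cyclohexyl]butane (C9 epimers) | CC(C)(C)[Si](C)(C)OC(CCC(O[Si](C)(C)C(C)(C)C)[C@@]1(C)CCCC(C)(C)[C@@H]1CCC(C)=C)[C@@]1(C)CCCC(C)(C)[C@@H]1CCC(C)=C | intermediate
14 | 1,4-bis[(1S,2S)-1,3,3-trimethyl-2-(3-methylbut-3-en-1-yl)cyclohexyl]butane-1,4-diol (C9 epimers) | OC(CCC(O)[C@@]1(C)CCCC(C)(C)[C@@H]1CCC(C)=C)[C@@]1(C)CCCC(C)(C)[C@@H]1CCC(C)=C | intermediate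
15 | 1,4-bis[(1S,2S)-1,3,3-trimethyl-2-(3-methylbut-3-en-1-yl)cyclohexyl]butane-1,4-dione | O=C(CCC(=O)[C@@]1(C)CCCC(C)(C)[C@@H]1CCC(C)=C)[C@@]1(C)CCCC(C)(C)[C@@H]1CCC(C)=C | intermediate
16 | 2,5-bis[(1S,2S)-1,3,3-trimethyl-2-(3-methylbut-3-en-1-yl)cyclohexyl]hexa-1,5-diene | C=C(CCC(=C)[C@@]1(C)CCCC(C)(C)[C@@H]1CCC(C)=C)[C@@]1(C)CCCC(C)(C)[C@@H]1CCC(C)=C | intermediate
17 | 1,2-bis[(4aS,8aS)-2,5,5,8a-tetramethyl-3,4,4a,5,6,7,8,8a-octahydronaphthalen-1-yl]ethane | CC1=C(CCC2=C(C)CC[C@H]3C(C)(C)CCC[C@]23C)[C@@]2(C)CCCC(C)(C)[C@@H]2CC1 | target

## Step count and least certain steps

Total step count: 11. Longest linear sequence: 10 steps (steps 1 and 3–11; step 2 is a one-step side branch).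

**Step 3 (key step).** Two things are most likely to go wrong. First, alkyl transfer to C5 may be slow or incomplete, because the α-methyl group lowers the electrophilicity of the enone and the C4 gem-dimethyl group shields C5; a slow catalysed path also gives the unselective background reaction room. Second, the aldol trapping may fail: the tetrasubstituted enolate must form a quaternary centre next to C5, so the addition can be slow and reversible; the enolisable dialdehyde can transfer a proton; and after the first addition the second aldehyde can be held as a cyclic zinc hemiacetal, which stops the sequence at the mono-adduct or opens an internal hydride shift (aldol–Tishchenko) to the C1 ketone. The fallback separates the two events. It sets out from 6: copper-catalysed asymmetric conjugate addition of the more reactive Grignard reagent 2 (CuBr·SMe2 with the ferrocenyl diphosphine (R)-1-[(S)-2-(diphenylphosphino)ferrocenyl]ethyldicyclohexylphosphine or its enantiomer, whichever gives S at C5, Et2O, −78 → −30 °C), and trapping of the magnesium enolate with Me3SiCl/Et3N, gives trimethyl{[(3S)-2,4,4-trimethyl-3-(3-methylbut-3-en-1-yl)cyclohex-1-en-1-yl]oxy}silane F1, which is purified. A twofold Mukaiyama aldol addition of F1 to 5 (TiCl4, CH2Cl2, −78 °C), which involves no basic enolate and no free aldolate, then returns to the route at 9.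

**Step 11.** The double ring-closing metathesis has to load ruthenium onto 1,1-disubstituted olefins, one of them neopentyl, and form two tetrasubstituted double bonds. The likely failures are catalyst decay before the second closure, stalling after one ring, and ruthenium hydride-induced migration of the isopropenyl double bond, which would lead to ring-contracted products. The fallback replaces olefin metathesis by carbonyl coupling. It sets out from 15: ozonolysis of both isopropenyl groups (O3, CH2Cl2/MeOH, −78 °C; Me2S) gives 1,4-bis[(1S,2S)-1,3,3-trimethyl-2-(3-oxobutyl)cyclohexyl]butane-1,4-dione F2. A twofold intramolecular McMurry coupling of its two 1,6-diketone pairs (TiCl3(DME)1.5, Zn–Cu couple, DME, reflux, slow addition) closes both rings B with the tetrasubstituted C8=C9 bonds and returns at 17, bypassing steps 10 and 11.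

**Step 6 (with step 7).** The C1 carbinol is neopentyl and flanked by the bulky C10 substituent, so thioacylation may be slow; forcing it risks elimination and silyl migration between the C9 and C1 oxygens, and in step 7 intramolecular hydrogen transfer or radical cyclisation may compete if the stannane concentration drops. The fallback avoids the alcohol and the radical altogether. It sets out from 10: condensation with 4-methylbenzenesulfonohydrazide (EtOH, reflux) gives the bis(4-methylbenzenesulfonylhydrazone) of 10 F3, and reduction with catecholborane (CHCl3, 0 °C → rt) followed by NaOAc·3H2O at reflux expels sulfinate and dinitrogen and returns at 13, bypassing steps 5–7.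

**Step 10.** Methylenation may stop after one ketone, or be diverted to titanium enolates, because each carbonyl is shielded by the quaternary C10. The fallback is a Peterson olefination. It sets out from 15: addition of Me3SiCH2Li in the presence of CeCl3 (THF, −78 °C → rt) gives the bis(β-hydroxysilane) 2,5-bis[(1S,2S)-1,3,3-trimethyl-2-(3-methylbut-3-en-1-yl)cyclohexyl]-1,6-bis(trimethylsilyl)hexane-2,5-diol F4, and elimination with KH in THF returns at 16.

## Further compounds

F1 | step 3 | trimethyl{[(3S)-2,4,4-trimethyl-3-(3-methylbut-3-en-1-yl)cyclohex-1-en-1-yl]oxy}silane | C=C(C)CC[C@@H]1C(C)=C(O[Si](C)(C)C)CCC1(C)C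
F2 | step 11 | 1,4-bis[(1S,2S)-1,3,3-trimethyl-2-(3-oxobutyl)cyclohexyl]butane-1,4-dione | O=C(CCC(=O)[C@@]1(C)CCCC(C)(C)[C@@H]1CCC(C)=O)[C@@]1(C)CCCC(C)(C)[C@@H]1CCC(C)=O
F3 | step 6 | bis(4-methylbenzenesulfonylhydrazone) of 10 | CC(C)(C)[Si](C)(C)OC(CCC(O[Si](C)(C)C(C)(C)C)[C@@]1(C)C(=NNS(=O)(=O)c2ccc(C)cc2)CCC(C)(C)[C@@H]1CCC(C)=C)[C@@]1(C)C(=NNS(=O)(=O)c2ccc(C)cc2)CCC(C)(C)[C@@H]1CCC(C)=C
F4 | step 10 | 2,5-bis[(1S,2S)-1,3,3-trimethyl-2-(3-methylbut-3-en-1-yl)cyclohexyl]-1,6-bis(trimethylsilyl)hexane-2,5-diol (carbinol epimers) | C[Si](C)(C)CC(O)(CCC(O)(C[Si](C)(C)C)[C@@]1(C)CCCC(C)(C)[C@@H]1CCC(C)=C)[C@@]1(C)CCCC(C)(C)[C@@H]1CCC(C)=C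
A1 | alternative 1 | bis(1-methylcyclohexa-2,5-diene-1-carboxamide) with both quaternary C10 centres, C8=C9 olefins, C5 methyl enol ethers and (S)-2-(methoxymethyl)pyrrolidine amides | COC[C@@H]1CCCN1C(=O)[C@@]1(C)C(OC)=CCC(C)=C1CCC1=C(C)CC=C(OC)[C@]1(C)C(=O)N1CCC[C@H]1COC
A2 | alternative 1 | bibenzyl bis-benzamide: 1,2-bis{3-methoxy-6-methyl-2-[(S)-2-(methoxymethyl)pyrrolidine-1-carbonyl]phenyl}ethane | COC[C@@H]1CCCN1C(=O)c1c(OC)ccc(C)c1CCc1c(C)ccc(OC)c1C(=O)N1CCC[C@H]1COC
A3 | alternative 2 | (E)-1,2-bis[(4aS,8aS)-2,5,5,8a-tetramethyl-3,4,4a,5,6,7,8,8a-octahydronaphthalen-1-yl]ethene | CC1=C(/C=C/C2=C(C)CC[C@H]3C(C)(C)CCC[C@]23C)[C@@]2(C)CCCC(C)(C)[C@@H]2CC1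
A4 | alternative 2 | (4aS,8aS)-2,5,5,8a-tetramethyl-3,4,4a,5,6,7,8,8a-octahydronaphthalen-1-yl trifluoromethanesulfonate | CC1=C(OS(=O)(=O)C(F)(F)F)[C@@]2(C)CCCC(C)(C)[C@@H]2CC1
A5 | alternative 2 | (E)-1,2-bis(tributylstannyl)ethene | CCCC[Sn](CCCC)(CCCC)/C=C/[Sn](CCCC)(CCCC)CCCC
A6 | alternative 3 | tetracyclic 3β,3′β-diol with exocyclic C8 and C8′ methylenes and 9α/9′α hydrogens | C=C1[C@H](CC[C@H]2C(=C)CC[C@H]3C(C)(C)[C@@H](O)CC[C@]23C)[C@@]2(C)CC[C@H](O)C(C)(C)[C@@H]2CC1
A7 | alternative 3 | acyclic (3S,3′S)-bis-epoxide with E C5=C10 olefins and trimethylsilylmethyl groups on C8 and C8′ (C7 and C11 trans across C8=C9) | CC1(C)O[C@H]1CC/C(C)=C/CC/C(C[Si](C)(C)C)=C/CC/C=C(C[Si](C)(C)C)/CC/C=C(C)/CC[C@@H]1OC1(C)C
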